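**Plan**

- Labdane numbering is used: ring A = C1–C5 and C10, ring B = C5–C10, C17 = exocyclic CH2, side chain = C11–C16. Cuts, last to first: the C14=C15 vinyl group (sulfur-ylide homologation of a C13 epoxide made by asymmetric epoxidation); C9–H with C8=C17 (allylic diazene transposition); C9–C11 (cross-coupling); C8–C17 (formylation of a C9 ketone); then C1–C10 and C3–C4 together; finally C4–C5.
- Enabling feature: in ring A the quaternary carbons C10 and C4 flank the C5 methine, and each is α to a carbonyl-level carbon once ring B carries a ketone at C9 (C4 has its own ester). This 1,3-dinucleophile can take up C1–C2–C3 as a 1,3-dielectrophile in a [3+3] annulation.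
- Forward: ring B is (S)-carvone; a propanoate unit is added to C5; a one-pot bis-alkylation with 1-chloro-3-iodopropane closes ring A; the isopropenyl helper at C7 is excised; the C9 ketone becomes a β-bromo enal that is coupled with the side chain; transposition, epoxidation and ylide opening finish the molecule.
- Stereochemistry: the carvone isopropenyl sets C5 (trans conjugate addition); C5 sets C10 (alkylation anti, hence the trans ring fusion); C4 follows from allylic strain in the ring-closing ester enolate; C9 from H delivery anti to the C10 methyl; C13 from reagent-controlled epoxidation.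

Key step: step 3

Remark: 5 and 7 are carried as mixtures at the propanoate α-carbon (future C4) and 9 at its hydroperoxy carbon; both centres are erased in the following bond change.

**Step 1**
Reactants: 1 methyl propanoate
Product: 3 1-methoxy-1-(trimethylsilyloxy)prop-1-ene (E/Z mixture), via lithium ester enolate 2 (not isolated)
Conditions: LiN(iPr)2, THF, −78 °C; Me3SiCl, −78 °C → rt; distillation
Reagents that add atoms: chlorotrimethylsilane, C[Si](C)(C)Cl
Why: Kinetic deprotonation of the ester and O-silylation of its lithium enolate is the standard preparation of a ketene silyl acetal, and the alkene geometry is immaterial because C4 is enolised again in step 3.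

**Step 2**
Reactants: 3 1-methoxy-1-(trimethylsilyloxy)prop-1-ene; 4 (S)-(+)-carvone
Product: 5 trimethylsilyl enol ether of the Michael adduct (propanoate at C5 trans to the C7 isopropenyl)
Conditions: HNTf2 (1 mol%), CH2Cl2, −78 °C; Et3N quench; filtration through basic alumina
Reagents that add atoms: none
Why: In this silyl-transfer Mukaiyama–Michael addition the ketene acetal should attack C5 of the silyl-activated enone axially and anti to the C7 isopropenyl group, which sets C5, while the silyl group ends on the C9 oxygen and so fixes the enol ether as C9=C10.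

**Step 3**
Reactants: 5 trimethylsilyl enol ether; 6 1-chloro-3-iodopropane
Product: 8 trans-fused bicyclic keto ester with the C7 isopropenyl group, via 3-chloropropyl keto ester 7 (not isolated)
Conditions: (Me2N)3S+ Me3SiF2− (1.1 equiv), 6 (1.05 equiv), THF, −78 → −20 °C; then LiN(iPr)2 (2.4 equiv), DMPU, −78 → 0 °C; aq NH4Cl
Reagents that add atoms: none
Why: Fluoride unmasks the regiodefined C9=C10 enolate, which displaces iodide of 6 at C10 (C1–C10) while the ester is still neutral; LiN(iPr)2 then forms the dianion (C8 ketone enolate plus C4 ester enolate), whose ester enolate displaces chloride at C3 (C3–C4). The closest known types are the fluoride-mediated regiospecific alkylation of enol silyl ethers and the intramolecular alkylation of ester enolates, merged here into a [3+3] bis-alkylation annulation. Ring A closes in the 6-(enolexo)-exo-tet mode through a chair transition state. C10 is set by axial attack anti to the pseudoaxial C5 substituent, which puts C1 trans to C4 on ring B and so fixes the trans ring fusion. C4 is set by allylic strain: H5 eclipses the enolate double bond and the tether can reach C4 only from the C10 side, so the C4 methyl should end axial (cis to the C10 methyl) and the ester equatorial. The step needs C10 to react before C4 and the ester enolate to outrun the ketone enolate; the first is secured by the silyl enol ether (only C10 is nucleophilic in the first stage) and by iodide over chloride, the second by the higher nucleophilicity of the ester enolate within the dianion and the strain-free chair closure.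

**Step 4**
Reactants: 8 bicyclic keto ester with the C7 isopropenyl group
Product: 10 trans-decalone ester (C9 ketone), via methoxy hydroperoxide 9 (not isolated)
Conditions: O3, MeOH, −78 °C; then FeSO4·7H2O, PhSH, −78 °C → rt
Reagents that add atoms: none
Why: Ozonolysis in methanol gives the α-methoxy hydroperoxide, divalent iron reduces it to an alkoxy radical that loses methyl acetate by β-scission, and the C7 radical takes hydrogen from the thiol (dealkenylative hydrogenation), so the helper leaves and only C7 changes.

**Step 5**
Reactants: 10 trans-decalone ester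
Product: 12 β-bromo enal (Br at C9, CHO at C8), via bromovinyl iminium bromide 11 (not isolated)
Conditions: PBr3, DMF, CHCl3, 0 → 60 °C; then aq NaOAc
Reagents that add atoms: N,N-dimethylformamide, CN(C)C=O; phosphorus tribromide, BrP(Br)Br; water, O
Why: In this Vilsmeier–Haack bromoformylation the ketone can enolise only towards C8, so the formyl carbon (C17) enters at C8 and bromide replaces the C9 oxygen without touching a stereocentre.

**Step 6**
Reactants: 13 2-methyl-2-vinyloxirane (racemic)
Product: 14 2-methylidenebut-3-en-1-ol
Conditions: LiN(iPr)2, Et2O, 0 °C → rt; aq NH4Cl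
Reagents that add atoms: none
Why: In this base-promoted isomerisation of an epoxide to an allylic alcohol the only β-hydrogens are those of the methyl group, so elimination gives the dienol and the stereocentre of the racemic epoxide disappears.

**Step 7**
Reactants: 14 2-methylidenebut-3-en-1-ol
Product: 15 tert-butyldimethylsilyl ether of 14
Conditions: t-BuMe2SiCl, imidazole, CH2Cl2, 0 °C → rt
Reagents that add atoms: tert-butyldimethylsilyl chloride, CC(C)(C)[Si](C)(C)Cl
Why: Standard silylation of a primary alcohol keeps the C16 oxygen apart from the C17 alcohol that is activated in step 10.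

**Step 8**
Reactants: 15 silyl ether of the dienol; 12 β-bromo enal
Product: 18 C9-alkylated enal (side chain C11–C14 and C16 in place), via alkylzirconocene chloride 16 (not isolated), via alkylzinc chloride 17 (not isolated)
Conditions: 15 (1.5 equiv), Cp2Zr(H)Cl, THF, rt; ZnCl2, THF, 0 °C; then 12, Pd(OAc)2 (5 mol%), SPhos (10 mol%), THF, 50 °C
Reagents that add atoms: none
Why: Hydrozirconation should place zirconium at the terminal carbon of the monosubstituted vinyl group (the 1,1-disubstituted alkene is too hindered for Cp2Zr(H)Cl), and transmetalation to zinc followed by Negishi coupling with the activated β-bromo enal forms C9–C11 without creating a stereocentre.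

**Step 9**
Reactants: 18 C9-alkylated enal
Product: 19 primary allylic alcohol (C17–OH)
Conditions: NaBH4, CeCl3·7H2O, MeOH, 0 °C
Reagents that add atoms: none
Why: Luche reduction delivers hydride 1,2 to the enal and leaves the hindered C4 methyl ester, the silyl ether and both alkenes untouched.

**Step 10**
Reactants: 19 primary allylic alcohol
Product: 22 exocyclic alkene with C9–H set (silyl ether), via allylic sulfonylhydrazine 20 (not isolated), via allylic diazene 21 (not isolated)
Conditions: 2-nitrobenzenesulfonylhydrazide, PPh3, diethyl azodicarboxylate, THF, −30 °C; then rt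
Reagents that add atoms: none
Why: Mitsunobu displacement by the sulfonylhydrazide, loss of sulfinic acid and retro-ene loss of N2 from the allylic diazene (reductive 1,3-transposition) move the double bond to C8=C17 and should deliver H to C9 on the face anti to the axial C10 methyl, which sets C9 with the side chain equatorial.

**Step 11**
Reactants: 22 silyl ether
Product: 23 side-chain allylic alcohol
Conditions: Bu4NF, THF, 0 °C → rt
Reagents that add atoms: none
Why: Fluoride cleaves the primary silyl ether while the ester and both alkenes are inert, and no stereocentre is affected.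

**Step 12**
Reactants: 23 side-chain allylic alcohol
Product: 24 (S)-epoxy alcohol at C13
Conditions: Ti(OiPr)4 (10 mol%), L-(+)-diethyl tartrate (12 mol%), t-BuOOH, 4 Å molecular sieves, CH2Cl2, −20 °C
Reagents that add atoms: tert-butyl hydroperoxide, CC(C)(C)OO
Why: Sharpless asymmetric epoxidation acts only on the allylic alcohol (the C8=C17 alkene has no directing hydroxyl) and with the L-(+)-tartrate should give the (S)-2,2-disubstituted glycidol by reagent control, which sets C13.

**Step 13**
Reactants: 24 epoxy alcohol
Product: 25 target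
Conditions: Me3S+ I− (5 equiv), n-BuLi (4.8 equiv), THF, −10 °C → rt
Reagents that add atoms: trimethylsulfonium iodide, C[S+](C)C.[I-]
Why: Dimethylsulfonium methylide opens the epoxide at its CH2 carbon and the sulfonium betaine then eliminates dimethyl sulfide (one-carbon homologation of an epoxide to an allylic alcohol), so C14=C15 forms with retention at C13 (the descriptor changes from S to R only by priority), the only possible Payne rearrangement being degenerate.

**Compound list**

1 | methyl propanoate | CCC(=O)OC | starting material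
2 | lithium 1-methoxyprop-1-en-1-olate | CC=C(OC)[O-].[Li+] | intermediate
3 | 1-methoxy-1-(trimethylsilyloxy)prop-1-ene (E/Z mixture) | CC=C(OC)O[Si](C)(C)C | intermediate
4 | (S)-(+)-carvone, (5S)-2-methyl-5-(prop-1-en-2-yl)cyclohex-2-en-1-one | O=C1C[C@@H](C(C)=C)CC=C1C | starting material
5 | methyl 2-[(1R,5S)-2-methyl-5-(prop-1-en-2-yl)-3-(trimethylsilyloxy)cyclohex-2-en-1-yl]propanoate (both epimers at the propanoate α-carbon) | C[Si](C)(C)OC1=C(C)[C@@H](C(C)C(=O)OC)C[C@H](C(C)=C)C1 | intermediate
6 | 1-chloro-3-iodopropane | ClCCCI | starting material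
7 | methyl 2-[(1R,2R,5S)-2-(3-chloropropyl)-2-methyl-3-oxo-5-(prop-1-en-2-yl)cyclohexyl]propanoate (both epimers at the propanoate α-carbon) | O=C1C[C@@H](C(C)=C)C[C@H](C(C)C(=O)OC)[C@@]1(C)CCCCl | intermediate
8 | methyl (1S,4aR,7S,8aS)-1,4a-dimethyl-5-oxo-7-(prop-1-en-2-yl)decahydronaphthalene-1-carboxylate (trans ring fusion; 1-methyl cis to 4a-methyl) | O=C1C[C@@H](C(C)=C)C[C@H]2[C@@]1(C)CCC[C@]2(C)C(=O)OC | intermediate
9 | methyl (1S,4aR,7S,8aS)-7-(1-hydroperoxy-1-methoxyethyl)-1,4a-dimethyl-5-oxodecahydronaphthalene-1-carboxylate | O=C1C[C@@H](C(C)(OC)OO)C[C@H]2[C@@]1(C)CCC[C@]2(C)C(=O)OC | intermediate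
10 | methyl (1S,4aR,8aS)-1,4a-dimethyl-5-oxodecahydronaphthalene-1-carboxylate | O=C1CCC[C@H]2[C@@]1(C)CCC[C@]2(C)C(=O)OC | intermediate
11 | N-{[(4aR,5S,8aR)-1-bromo-5-(methoxycarbonyl)-5,8a-dimethyl-3,4,4a,5,6,7,8,8a-octahydronaphthalen-2-yl]methylidene}-N-methylmethanaminium bromide | BrC1=C(C=[N+](C)C)CC[C@H]2[C@@]1(C)CCC[C@]2(C)C(=O)OC.[Br-] | intermediate
12 | methyl (1S,4aR,8aR)-5-bromo-6-formyl-1,4a-dimethyl-1,2,3,4,4a,7,8,8a-octahydronaphthalene-1-carboxylate | BrC1=C(C=O)CC[C@H]2[C@@]1(C)CCC[C@]2(C)C(=O)OC | intermediate
13 | 2-methyl-2-vinyloxirane (racemic) | CC1(CO1)C=C | starting material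
14 | 2-methylidenebut-3-en-1-ol | C=CC(=C)CO | intermediate
15 | tert-butyl(dimethyl)[(2-methylidenebut-3-en-1-yl)oxy]silane | C=CC(=C)CO[Si](C)(C)C(C)(C)C | intermediate
16 | chlorobis(cyclopentadienyl)[3-({[tert-butyl(dimethyl)silyl]oxy}methyl)but-3-en-1-yl]zirconium | Cl[Zr](CCC(=C)CO[Si](C)(C)C(C)(C)C)(C1C=CC=C1)C1C=CC=C1 | intermediate
17 | [3-({[tert-butyl(dimethyl)silyl]oxy}methyl)but-3-en-1-yl]zinc chloride | Cl[Zn]CCC(=C)CO[Si](C)(C)C(C)(C)C | intermediate
18 | methyl (1S,4aR,8aS)-5-[3-({[tert-butyl(dimethyl)silyl]oxy}methyl)but-3-en-1-yl]-6-formyl-1,4a-dimethyl-1,2,3,4,4a,7,8,8a-octahydronaphthalene-1-carboxylate | C=C(CO[Si](C)(C)C(C)(C)C)CCC1=C(C=O)CC[C@H]2[C@@]1(C)CCC[C@]2(C)C(=O)OC | intermediate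
19 | methyl (1S,4aR,8aS)-5-[3-({[tert-butyl(dimethyl)silyl]oxy}methyl)but-3-en-1-yl]-6-(hydroxymethyl)-1,4a-dimethyl-1,2,3,4,4a,7,8,8a-octahydronaphthalene-1-carboxylate | C=C(CO[Si](C)(C)C(C)(C)C)CCC1=C(CO)CC[C@H]2[C@@]1(C)CCC[C@]2(C)C(=O)OC | intermediate
20 | N-alkyl-N-(2-nitrobenzenesulfonyl)hydrazine formed from 19 at C17 | C=C(CO[Si](C)(C)C(C)(C)C)CCC1=C(CN(N)S(=O)(=O)c3ccccc3[N+](=O)[O-])CC[C@H]2[C@@]1(C)CCC[C@]2(C)C(=O)OC | intermediate
21 | allylic monoalkyl diazene at C17 | C=C(CO[Si](C)(C)C(C)(C)C)CCC1=C(CN=N)CC[C@H]2[C@@]1(C)CCC[C@]2(C)C(=O)OC | intermediate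
22 | methyl (1S,4aS,5R,8aS)-5-[3-({[tert-butyl(dimethyl)silyl]oxy}methyl)but-3-en-1-yl]-1,4a-dimethyl-6-methylidenedecahydronaphthalene-1-carboxylate | C=C(CO[Si](C)(C)C(C)(C)C)CC[C@@H]1C(=C)CC[C@H]2[C@@]1(C)CCC[C@]2(C)C(=O)OC | intermediate
23 | methyl (1S,4aS,5R,8aS)-5-[3-(hydroxymethyl)but-3-en-1-yl]-1,4a-dimethyl-6-methylidenedecahydronaphthalene-1-carboxylate | C=C(CO)CC[C@@H]1C(=C)CC[C@H]2[C@@]1(C)CCC[C@]2(C)C(=O)OC | intermediate
24 | methyl (1S,4aS,5R,8aS)-5-{2-[(2S)-2-(hydroxymethyl)oxiran-2-yl]ethyl}-1,4a-dimethyl-6-methylidenedecahydronaphthalene-1-carboxylate | C1O[C@]1(CO)CC[C@@H]2C(=C)CC[C@H]3[C@@]2(C)CCC[C@]3(C)C(=O)OC | intermediate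
25 | methyl (1S,4aS,5R,8aS)-5-[(3R)-3-hydroxy-3-(hydroxymethyl)pent-4-en-1-yl]-1,4a-dimethyl-6-methylidenedecahydronaphthalene-1-carboxylate | C=C[C@@](O)(CO)CC[C@@H]1C(=C)CC[C@H]2[C@@]1(C)CCC[C@]2(C)C(=O)OC | target

**Step count and risks**

Total step count: 13. Longest linear sequence: 11 steps (steps 1–5 and 8–13); steps 6 and 7 make the side-chain fragment.

Step 3 is the most likely to fail. In the first stage the naked enolate may alkylate on oxygen or exchange protons with the product ketone, and in the second stage the C8 ketone enolate may compete (O-alkylation or bridging C-alkylation) before the ester enolate closes ring A. The fallback sets out from 5 and returns at 8. The first stage is run alone and chloro ketone 7 is isolated. LiN(iPr)2 with Me3SiCl present (internal quench, −78 °C) then masks the ketone as its C8=C9 trimethylsilyl enol ether F1, so that the ester is the only carbon acid left. KN(SiMe3)2 in THF–DMPU closes ring A through the ester enolate alone, and dilute acid on work-up hydrolyses the enol ether to give 8.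

Step 8 is the second risk. Oxidative addition and transmetalation may be slow at the tetrasubstituted bromide next to the quaternary C10, the alkyl partner may lose β-hydride, or the organometallic may add to the aldehyde. The fallback is an alkylative 1,3-carbonyl transposition that sets out from 10 and 15 and returns at 18. Ketone 10 is formylated (NaH, HCO2Et) to the hydroxymethylene ketone F2, which butane-1-thiol and TsOH convert into the butylthiomethylene ketone F3. Diene 15 is hydrozirconated as in step 8 and 16 is quenched with I2 to give the homoallylic iodide F4. t-BuLi at −78 °C turns F4 into the alkyllithium F5, which adds to the ketone carbonyl of F3 to give the tertiary carbinol F6. Aqueous HCl in THF hydrolyses F6 with allylic transposition to enal 18.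

Step 10 is the third risk. Mitsunobu activation of the hindered allylic alcohol may be incomplete, or hydrogen delivery may leak to the wrong face of C9. The fallback sets out from 19 and returns at 22. ClCO2Me and pyridine convert 19 into the allylic methyl carbonate F7. Pd(OAc)2 and n-Bu3P with HCO2H–Et3N then carry out formate hydrogenolysis, in which the allylpalladium formate passes hydride to the more substituted terminus C9 from the metal-bearing, less hindered face and leaves the C8=C17 alkene of 22.

**Further compounds**

F1 | step 3 | methyl 2-[(1R,2R,5S)-2-(3-chloropropyl)-2-methyl-5-(prop-1-en-2-yl)-3-(trimethylsilyloxy)cyclohex-3-en-1-yl]propanoate | C[Si](C)(C)OC1=C[C@@H](C(C)=C)C[C@H](C(C)C(=O)OC)[C@@]1(C)CCCCl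
F2 | step 8 | methyl (1S,4aR,8aS)-6-(hydroxymethylidene)-1,4a-dimethyl-5-oxodecahydronaphthalene-1-carboxylate | O=C1C(=CO)CC[C@H]2[C@@]1(C)CCC[C@]2(C)C(=O)OC
F3 | step 8 | methyl (1S,4aR,8aS)-6-[(butylsulfanyl)methylidene]-1,4a-dimethyl-5-oxodecahydronaphthalene-1-carboxylate | O=C1C(=CSCCCC)CC[C@H]2[C@@]1(C)CCC[C@]2(C)C(=O)OC
F4 | step 8 | tert-butyl[(4-iodo-2-methylidenebutyl)oxy]dimethylsilane | ICCC(=C)CO[Si](C)(C)C(C)(C)C
F5 | step 8 | [3-({[tert-butyl(dimethyl)silyl]oxy}methyl)but-3-en-1-yl]lithium | [Li]CCC(=C)CO[Si](C)(C)C(C)(C)C
F6 | step 8 | methyl (1S,4aR,8aS)-6-[(butylsulfanyl)methylidene]-5-[3-({[tert-butyl(dimethyl)silyl]oxy}methyl)but-3-en-1-yl]-5-hydroxy-1,4a-dimethyldecahydronaphthalene-1-carboxylate (carbinol configuration immaterial) | C=C(CO[Si](C)(C)C(C)(C)C)CCC1(O)C(=CSCCCC)CC[C@H]2[C@@]1(C)CCC[C@]2(C)C(=O)OC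
F7 | step 10 | methyl (1S,4aR,8aS)-5-[3-({[tert-butyl(dimethyl)silyl]oxy}methyl)but-3-en-1-yl]-6-{[(methoxycarbonyl)oxy]methyl}-1,4a-dimethyl-1,2,3,4,4a,7,8,8a-octahydronaphthalene-1-carboxylate | C=C(CO[Si](C)(C)C(C)(C)C)CCC1=C(COC(=O)OC)CC[C@H]2[C@@]1(C)CCC[C@]2(C)C(=O)OC
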